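## The problem

1. Trigonochinene C (17) is a 3,4-seco-cleistanthane (cleistanthane numbering is used for every compound below). Ring A is gone, and its remains hang on ring B (C5–C10) as a methyl propanoate arm (C1–C3) on quaternary C10 and an isopropenyl group (C4, C18, C19) on the adjacent C5.
2. Ring B is fused through C8–C9 to ring C (C8, C9, C11–C14), a cross-conjugated cyclohexa-2,5-dienone substituted at every carbon except C11: C12=O, C13–CH3 (C17), C14–vinyl (C15, C16) and a tertiary hydroperoxide on C8.
3. There are three stereocentres, all R. C10 and C5 are vicinal, with the arm trans and C20 cis to the isopropenyl group. C8 lies 1,3 to C10 across sp2 carbon C9 and carries OOH on the face of C20.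
4. C10 and C5 can bias C8, but nothing in the target controls C10 and C5, so the absolute sense of this quaternary–tertiary pair must be brought in from outside.
5. The phenol that corresponds to ring C carries five contiguous substituents, with the vinyl group meta to oxygen between a methyl group and a ring carbon. No simple arene has this pattern, and electrophilic substitution cannot produce it.
6. Four groups forbid rough treatment, so the oxygen must come last: the doubly allylic tertiary hydroperoxide (reductants, acids, metals), the vinyl trienone (nucleophiles, radicals), the isopropenyl group (acid) and the methyl ester (hard nucleophiles).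
7. The enabling feature is that ring C with C17, together with C10, C20 and C1, is atom for atom the carbon skeleton of carvone with its carbonyl shifted from C14 to C12. C10(C20)=C1 is carvone's isopropenyl group on C9, C8 is its enolisable α′ carbon, and C7–C6–C5=C4(C18)(C19) is a homoprenyl chain.
8. In the resulting 1,7-diene, one radical event would make ring B, both permanent stereocentres and both remnants of ring A: addition of •CH2CO2Me to C1, then closure of the C10 radical on C5.

## Retrosynthesis

**C8–O.** Ring C of 17 is a 4-alkyl-4-hydroperoxycyclohexa-2,5-dienone, which is the adduct of O2 to the para carbon of phenol 16. Cutting any C–C bond first would carry the peroxide through further steps that it would not survive. Compound 16 has one stereocentre less, no peroxide, and a robust arene in place of the trienone. The forward reaction with singlet oxygen must hit C8 rather than the vinyl or isopropenyl group, and it must come from the face of C20.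

**The aromatic sextet (C9=C11, H8).** Phenol 16 is taken back through trienone 15 and silyl ether 14 to dienone 12 by returning hydrogen to C8, C9 and C11. Cutting a substituent off the arene instead (for example the vinyl group by cross-coupling) would leave the substitution pattern unsolved. De-aromatising turns C8 and C9 into sp3 centres that can relay configuration to C10 and C5 and are erased afterwards. Dienone 12 has two more stereocentres on paper, but it shows a 2-methyl-3-vinylcyclohex-2-enone, which has a short retron. The forward reaction asks only for regioselective α′,β′-dehydrogenation (C11–C9); tautomerisation does the rest.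

**C14–C15 with a 1,3-shift of oxygen (C12 to C14).** Dienone 12 comes from tertiary alcohol 11 by oxidative allylic transposition, and 11 comes from enone 10 and a vinyl nucleophile. The neighbouring option is conjugate addition of vinyl to a C12 enone followed by re-oxidation. That is longer, and it would make C8 a γ carbon, whereas with the carbonyl at C14 it is an α′ carbon. Enone 10 lacks the sensitive diene and shows ring C as a plain carvone ring. The forward steps need 1,2-addition beside an ester and migration of oxygen to C12 rather than to C16.

**Key cut: C10–C5 and C1–C2 (and one hydrogen back on C18).** Enone 10 falls apart into diene 5 and the radical •CH2CO2Me carried by xanthate 8, with tertiary xanthate 9 as the stored form of the last radical.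
- Cutting C9–C10 or C5–C6 instead would leave the quaternary carbon to an intermolecular attack.
- Cutting only C10–C1 (Michael logic) needs a carbonyl at C9 that ring C cannot offer.
- Diene 5 is monocyclic and has no quaternary carbon. It has two stereocentres, one bought and one set by it.
- The forward reaction must attack C1 first, close 6-exo before the C10 radical is lost, run through a chair with C20 axial, and end as an isopropenyl group.

**C8–C7.** Diene 5 comes from dienolate 4 of (R)-carvone 3 and iodide 2, which is made from commercial bromide 1. Xanthate 8 comes from 6 and 7. Alkylation at the α′ carbon anti to the isopropenyl group is standard carvone chemistry. In the usual diterpenoid drawing, (R)-carvone has H9 on the β face. This puts H8 α, C20 α and H5 β, and that arrangement is the (5R,10R) series of 16 and 17.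

## Roads not taken

**Alternative 1:** reconnect C3–C4 (the most obvious route, which follows the biogenesis).
- An aryl epoxydiene A1 would be closed by cation–olefin bicyclisation, and oxidation would give tricyclic ketone A2.
- Ring A would then be cut between C3 and C4 by Baeyer–Villiger oxidation and elimination or by Beckmann fragmentation.
- The vinyl group would be installed by cross-coupling, the phenol freed, and 16 oxygenated as here.
- The chosen plan is better for three reasons. A1 needs the awkward pentasubstituted arene made beforehand. Ring A (two C–C bonds, an enantioselective epoxidation, a C3 oxygen) is built only to be destroyed. The vinyl group and the phenol must stay masked through acid and peracid steps, and that adds protecting-group and redox operations.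

**Alternative 2:** cut away all of ring C and build ring B first.
- Copper-catalysed asymmetric conjugate addition of an isopropenyl nucleophile to 2-methylcyclohexenone, with trapping by methyl acrylate, would give keto ester A3.
- Elaboration to dienynone A4, then ring-closing enyne metathesis (second-generation Grubbs catalyst) and tautomerisation, would deliver the 3-vinylphenol 16 directly.
- The metathesis is attractive, but the run-up consumes its gain. The C9 carbonyl of A3 is neopentyl and competes with an unhindered ester. The C8 enolate can attack the C3 ester to give a bicyclo[3.3.1]nonanedione.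
- An ethynyl group at C8 and an acylmethyl group at C9 each need several steps, and the absolute configuration depends on a demanding catalysis on an α-substituted enone.

**Alternative 3:** arene first, cutting C10–C1 and C5–C4.
- Asymmetric Michael addition of a 1-methyl-2-tetralone to methyl acrylate would give A5, with C10 set.
- The C5 carbonyl would then have to become CH–isopropenyl, the bromide a vinyl group, and the methyl ether a phenol.
- The tetralone again needs the five-substituent arene. Converting a ketone next to a quaternary carbon into a tertiary isopropenyl-bearing stereocentre has no reliable control element. The final ether cleavage must also spare an ester and two alkenes.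

Key step: step 4

Remark on the chemistry: α/β refer to the usual diterpenoid drawing (ring C upper right). Alcohol 11 is drawn as the epimer from axial β-face attack, and either C14 epimer gives 12.

## Steps

Step 1
Reactants: 1 5-bromo-2-methylpent-2-ene
Product: 2 5-iodo-2-methylpent-2-ene
Conditions: NaI, acetone, reflux
Reagents that add atoms: sodium iodide, [Na+].[I-]
Why: Finkelstein halide exchange driven by precipitation of NaBr; the iodide is wanted because the carvone enolate alkylates unactivated primary bromides sluggishly.

Step 2
Reactants: 3 (R)-(−)-carvone; 2 5-iodo-2-methylpent-2-ene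
Product: 5 (5R,6S)-2-methyl-6-(4-methylpent-3-en-1-yl)-5-(prop-1-en-2-yl)cyclohex-2-en-1-one, via lithium dienolate 4 (not isolated)
Conditions: LiN(iPr)2, THF, −78 °C; then 2, DMPU, −78 °C to rt
Reagents that add atoms: none
Why: Kinetic deprotonation of carvone occurs at the α′ carbon (C8) and SN2 alkylation of the cross-conjugated dienolate takes place anti to the neighbouring isopropenyl group. The trans (diequatorial) product is also the thermodynamic one, so a cis fraction can be equilibrated with base; the temporary C8 centre is thus set by the purchased C9 centre.

Step 3
Reactants: 6 methyl bromoacetate; 7 potassium O-ethyl dithiocarbonate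
Product: 8 methyl 2-[(ethoxycarbonothioyl)sulfanyl]acetate
Conditions: acetone, 0 °C to rt
Reagents that add atoms: none
Why: SN2 displacement of bromide by the soft sulfur nucleophile, the standard preparation of S-alkyl O-ethyl dithiocarbonates.

Step 4
Reactants: 5 (5R,6S)-6-homoprenylcarvone; 8 methyl 2-[(ethoxycarbonothioyl)sulfanyl]acetate
Product: 10 methyl 3-[(1S,2R,4aS,8aR)-1,6-dimethyl-5-oxo-2-(prop-1-en-2-yl)-1,2,3,4,4a,5,8,8a-octahydronaphthalen-1-yl]propanoate (trans-fused; H8 α, H9 β, C20 α, H5 β), via tertiary xanthate 9 (not isolated)
Conditions: 8 (2 equiv), dilauroyl peroxide (substoichiometric, in portions), degassed EtOAc, reflux; then solvent change to PhCl, reflux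
Reagents that add atoms: none
Why: Xanthate group-transfer radical addition–cyclisation, the degenerative-transfer form of the Kharasch addition, ended by a Chugaev-type syn-elimination. The peroxide sets free the electrophilic radical •CH2CO2Me from 8, which should add to the unhindered terminal C1 of the 1,1-disubstituted isopropenyl group and not to the internal trisubstituted C5=C4 bond (steric retardation at the attacked carbon) or to the electron-poor enone (polarity mismatch); this makes C1–C2 and a nucleophilic tertiary radical at C10. Capture of that radical by 8 is reversible, so it keeps returning to the chain until it closes ring B irreversibly in the 6-exo-trig mode on C5, the less substituted end of the prenyl bond (C10–C5), and the tertiary C4 radical is stored as 9. The closure runs through a chair-like transition state built on the trans-diequatorial arms at C8 and C9 of ring C, so rings B and C become trans-fused. C10 is controlled by C9: in the reactive rotamer H9 lies next to the larger CH2CH2CO2Me group of the planar radical, which becomes equatorial, while the smaller C20 takes the crowded axial site anti to H9. C5 is controlled by the same chair: the C4 terminus sits pseudo-equatorial, which places H5 anti to C20 and the future isopropenyl group trans to the propanoate arm. On heating, 9 loses EtOC(S)SH through a cyclic transition state that takes one of six methyl hydrogens, since the alternative C5=C4 alkene would press against quaternary C10 (allylic 1,3-strain), and the isopropenyl group appears only after the radical phase is over, so it cannot be attacked again.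

Step 5
Reactants: 10 bicyclic enone
Product: 11 methyl 3-[(1S,2R,4aS,5R,8aR)-5-ethenyl-5-hydroxy-1,6-dimethyl-2-(prop-1-en-2-yl)-1,2,3,4,4a,5,8,8a-octahydronaphthalen-1-yl]propanoate
Conditions: CH2=CHMgBr, THF, −78 to −40 °C; aqueous quench
Reagents that add atoms: vinylmagnesium bromide, C=C[Mg]Br
Why: Grignard 1,2-addition to the enone carbonyl, which at low temperature is far more electrophilic than the methyl ester. Axial attack from the β face is expected, but the C14 configuration is erased in step 6.

Step 6
Reactants: 11 tertiary bis-allylic alcohol
Product: 12 methyl 3-[(1S,2R,4aS,8aR)-5-ethenyl-1,6-dimethyl-7-oxo-2-(prop-1-en-2-yl)-1,2,3,4,4a,7,8,8a-octahydronaphthalen-1-yl]propanoate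
Conditions: pyridinium chlorochromate [C5H5NH][CrO3Cl], SiO2, CH2Cl2, rt
Reagents that add atoms: pyridinium chlorochromate, [O-][Cr](=O)(=O)Cl.c1cc[nH+]cc1
Why: Babler–Dauben oxidative 1,3-transposition: the chromate ester of the tertiary allylic alcohol shifts suprafacially to C12 and is oxidised there, as in the known alkylative enone transposition of carvone, which tolerates the isopropenyl group. Of the two allyl termini the secondary ring carbon C12 bears positive charge better than primary C16, and its use gives the fully conjugated, tetrasubstituted dienone.

Step 7
Reactants: 12 vinyl dienone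
Product: 14 trimethylsilyl cross-conjugated dienol ether of 12 (C11=C12–OSiMe3; all stereocentres as in 12), via lithium enolate 13 (not isolated)
Conditions: LiN(iPr)2 (1.05 equiv), THF, −78 °C; Me3SiCl
Reagents that add atoms: chlorotrimethylsilane, C[Si](C)(C)Cl
Why: Kinetic deprotonation of a cyclohexenone takes place at the α′ carbon (C11), which is also more acidic than the ester α-CH2; O-silylation traps the enolate.

Step 8
Reactants: 14 silyl dienol ether
Product: 16 methyl 3-[(1R,2R)-5-ethenyl-7-hydroxy-1,6-dimethyl-2-(prop-1-en-2-yl)-1,2,3,4-tetrahydronaphthalen-1-yl]propanoate, via cross-conjugated trienone 15 (not isolated)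
Conditions: Pd(OAc)2 (1.1 equiv), MeCN, rt
Reagents that add atoms: none
Why: Saegusa–Ito oxidation: palladation at C11 and syn β-hydride elimination of H9 give 15, the keto tautomer of a phenol, which loses H8 and aromatises at once. The relay centres C8 and C9 are erased after use; C5 and C10 are not touched.

Step 9
Reactants: 16 phenol
Product: 17 trigonochinene C, methyl 3-[(1R,2R,4aR)-5-ethenyl-4a-hydroperoxy-1,6-dimethyl-7-oxo-2-(prop-1-en-2-yl)-1,2,3,4,4a,7-hexahydronaphthalen-1-yl]propanoate
Conditions: O2, meso-tetraphenylporphyrin (cat.), visible light, CH2Cl2–MeOH, −20 °C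
Reagents that add atoms: dioxygen, O=O
Why: Biomimetic dearomatising photooxygenation: singlet oxygen attacks para-alkylphenols at the carbon para to OH to give 4-hydroperoxycyclohexa-2,5-dienones, and an electron-rich phenol reacts much faster than a 1,1-disubstituted alkene (ene reaction) or a styrene. Attack on the α face, syn to the axial C20 methyl group, lets C8 pyramidalise with an axial C–O bond while ring B passes from half-chair to chair with both large groups equatorial. Attack on the other face would force a twist-boat, so the (8R) isomer should prevail.

## Compound list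

1 | 5-bromo-2-methylpent-2-ene | CC(C)=CCCBr | starting material
2 | 5-iodo-2-methylpent-2-ene | CC(C)=CCCI | intermediate
3 | (R)-(−)-carvone | CC1=CC[C@H](CC1=O)C(C)=C | starting material
4 | lithium (3R)-6-methyl-3-(prop-1-en-2-yl)cyclohexa-1,5-dien-1-olate | CC1=CC[C@@H](C(C)=C)C=C1[O-].[Li+] | intermediate
5 | (5R,6S)-2-methyl-6-(4-methylpent-3-en-1-yl)-5-(prop-1-en-2-yl)cyclohex-2-en-1-one | CC1=CC[C@@H](C(C)=C)[C@H](CCC=C(C)C)C1=O | intermediate
6 | methyl bromoacetate | COC(=O)CBr | starting material
7 | potassium O-ethyl dithiocarbonate | CCOC(=S)[S-].[K+] | starting material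
8 | methyl 2-[(ethoxycarbonothioyl)sulfanyl]acetate | CCOC(=S)SCC(=O)OC | intermediate
9 | methyl 3-[(1S,2S,4aS,8aR)-2-{2-[(ethoxycarbonothioyl)sulfanyl]propan-2-yl}-1,6-dimethyl-5-oxo-1,2,3,4,4a,5,8,8a-octahydronaphthalen-1-yl]propanoate | CC1=CC[C@@H]2[C@H](CC[C@H](C(C)(C)SC(=S)OCC)[C@@]2(C)CCC(=O)OC)C1=O | intermediate
10 | methyl 3-[(1S,2R,4aS,8aR)-1,6-dimethyl-5-oxo-2-(prop-1-en-2-yl)-1,2,3,4,4a,5,8,8a-octahydronaphthalen-1-yl]propanoate | CC1=CC[C@@H]2[C@H](CC[C@H](C(C)=C)[C@@]2(C)CCC(=O)OC)C1=O | intermediate
11 | methyl 3-[(1S,2R,4aS,5R,8aR)-5-ethenyl-5-hydroxy-1,6-dimethyl-2-(prop-1-en-2-yl)-1,2,3,4,4a,5,8,8a-octahydronaphthalen-1-yl]propanoate | C=C[C@]1(O)C(C)=CC[C@@H]2[C@@H]1CC[C@H](C(C)=C)[C@@]2(C)CCC(=O)OC | intermediate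
12 | methyl 3-[(1S,2R,4aS,8aR)-5-ethenyl-1,6-dimethyl-7-oxo-2-(prop-1-en-2-yl)-1,2,3,4,4a,7,8,8a-octahydronaphthalen-1-yl]propanoate | C=CC1=C(C)C(=O)C[C@@H]2[C@@H]1CC[C@H](C(C)=C)[C@@]2(C)CCC(=O)OC | intermediate
13 | lithium C11=C12 enolate of 12 | C=CC1=C(C)C([O-])=C[C@@H]2[C@@H]1CC[C@H](C(C)=C)[C@@]2(C)CCC(=O)OC.[Li+] | intermediate
14 | trimethylsilyl C11=C12 dienol ether of 12 | C=CC1=C(C)C(O[Si](C)(C)C)=C[C@@H]2[C@@H]1CC[C@H](C(C)=C)[C@@]2(C)CCC(=O)OC | intermediate
15 | methyl 3-[(1R,2R,4aS)-5-ethenyl-1,6-dimethyl-7-oxo-2-(prop-1-en-2-yl)-1,2,3,4,4a,7-hexahydronaphthalen-1-yl]propanoate | C=CC1=C(C)C(=O)C=C2[C@@H]1CC[C@H](C(C)=C)[C@@]2(C)CCC(=O)OC | intermediate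
16 | methyl 3-[(1R,2R)-5-ethenyl-7-hydroxy-1,6-dimethyl-2-(prop-1-en-2-yl)-1,2,3,4-tetrahydronaphthalen-1-yl]propanoate | C=Cc1c(C)c(O)cc2c1CC[C@H](C(C)=C)[C@@]2(C)CCC(=O)OC | intermediate
17 | trigonochinene C | C=CC1=C(C)C(=O)C=C2[C@]1(OO)CC[C@H](C(=C)C)[C@@]2(C)CCC(=O)OC | target

## Step count and risk

Total step count: 9. Longest linear sequence: 8 steps (1, 2, 4, 5, 6, 7, 8, 9), of which 7 start from (R)-carvone.

**Step 4 (key step).**
- The C10 radical may be lost before it closes the ring. Possible causes are irreversible elimination from its own tertiary xanthate, 1,5-hydrogen transfer from the allylic C6–H, and oxidation by the peroxide followed by lactonisation onto the ester.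
- Discrimination between CH3 and the CH2 arm at C10 may be only moderate, because both begin with a carbon of similar size.
- Fallback, from 5 back to 10: the acceptor is made faster and self-terminating.
  - Allylic oxidation of the prenyl group of 5 (SeO2 cat., tBuOOH, CH2Cl2) should give the (E)-allylic alcohol F1.
  - Mesylation and displacement (MeSO2Cl, Et3N; then EtSO2Na, DMF) should give the allyl ethyl sulfone F2.
  - With 8 and dilauroyl peroxide, the same C10 radical closes on an activated double bond. The C4 radical then ends the sequence by β-scission of the ethylsulfonyl radical, which writes the isopropenyl group of 10 regiospecifically.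
  - Loss of SO2 leaves an ethyl radical that carries the chain by attack on 8. This is the known tin-free radical allylation.

**Step 2.**
- The SN2 reaction of an unactivated iodide is slow, so proton transfer between enolate and product may lead to polyalkylation and loss of regiocontrol.
- Fallback, from 3 back to 5:
  - Condensation with Me2NNH2 should give the carvone dimethylhydrazone F3.
  - Its lithium aza-enolate (LiN(iPr)2, THF) is more nucleophilic and does not equilibrate. Alkylation with 2 should give the alkylated hydrazone F4.
  - Hydrolysis with Cu(OAc)2 in aqueous THF, followed by base equilibration, returns 5.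

**Step 6.**
- The doubly allylic alcohol may ionise and dehydrate, and the chromate may migrate to the vinyl terminus, because both allyl systems are available.
- Fallback, from 10 back to 12:
  - HC≡CMgBr should give the ethynyl carbinol F5, which has only one allyl terminus and ionises less readily.
  - Pyridinium chlorochromate should give the enynone F6.
  - Semihydrogenation (H2, Pd/CaCO3 poisoned with Pb(OAc)2, quinoline) returns 12.

**Step 8.**
- The diene and the isopropenyl group may compete for divalent palladium.
- The required syn alignment of C11–Pd with the single, axial C9–H may be hard to reach.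
- Fallback, from 14 back to 16:
  - N-bromosuccinimide (THF, −78 °C) should brominate axially to the 11α-bromo ketone F7, in which bromine is antiperiplanar to H9.
  - E2 elimination (Li2CO3, LiBr, DMF, heat) gives 15 and hence 16.

**Step 9.**
- Facial selectivity may be poor, because the stereoelectronically preferred face is also the face of the C20 methyl group and the seco ring B is conformationally mobile.
- A slow ene reaction at the isopropenyl group may occur on long irradiation.
- Fallback, from 16 back to 16 (a recycling loop in place of a selective step):
  - The 8-epi-hydroperoxide F8 is separated by chromatography.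
  - It is reduced with PPh3 to the 8-epi-quinol F9.
  - Reductive aromatisation (Zn, AcOH) returns 16 for another pass.

## Further compounds

F1 | step 4 | (5R,6S)-6-[(3E)-5-hydroxy-4-methylpent-3-en-1-yl]-2-methyl-5-(prop-1-en-2-yl)cyclohex-2-en-1-one | CC1=CC[C@@H](C(C)=C)[C@H](CC/C=C(\C)CO)C1=O
F2 | step 4 | (5R,6S)-6-[(3E)-5-(ethylsulfonyl)-4-methylpent-3-en-1-yl]-2-methyl-5-(prop-1-en-2-yl)cyclohex-2-en-1-one | CC1=CC[C@@H](C(C)=C)[C@H](CC/C=C(\C)CS(=O)(=O)CC)C1=O
F3 | step 2 | (R)-carvone N,N-dimethylhydrazone | CC1=CC[C@H](CC1=NN(C)C)C(C)=C
F4 | step 2 | N,N-dimethylhydrazone of 5 | CC1=CC[C@@H](C(C)=C)[C@H](CCC=C(C)C)C1=NN(C)C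
F5 | step 6 | 14-ethynyl analogue of 11 (ethynyl β, OH α) | C#C[C@]1(O)C(C)=CC[C@@H]2[C@@H]1CC[C@H](C(C)=C)[C@@]2(C)CCC(=O)OC
F6 | step 6 | 14-ethynyl analogue of 12 (enynone) | C#CC1=C(C)C(=O)C[C@@H]2[C@@H]1CC[C@H](C(C)=C)[C@@]2(C)CCC(=O)OC
F7 | step 8 | 11α-bromo derivative of 12 | C=CC1=C(C)C(=O)[C@@H](Br)[C@@H]2[C@@H]1CC[C@H](C(C)=C)[C@@]2(C)CCC(=O)OC
F8 | step 9 | 8-epi-trigonochinene C | C=CC1=C(C)C(=O)C=C2[C@@]1(OO)CC[C@H](C(=C)C)[C@@]2(C)CCC(=O)OC
F9 | step 9 | 8-epi-8-hydroxy dienone (para-quinol) | C=CC1=C(C)C(=O)C=C2[C@@]1(O)CC[C@H](C(=C)C)[C@@]2(C)CCC(=O)OC
A1 | alternative 1 | (3R)-3-{(3E)-6-(2-bromo-4-methoxy-3-methylphenyl)-3-methylhex-3-en-1-yl}-2,2-dimethyloxirane | COc1ccc(CC/C=C(\C)CC[C@H]2OC2(C)C)c(Br)c1C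
A2 | alternative 1 | (4aR,10aS)-8-bromo-6-methoxy-1,1,4a,7-tetramethyl-3,4,4a,9,10,10a-hexahydrophenanthren-2(1H)-one | COc1cc2c(CC[C@@H]3C(C)(C)C(=O)CC[C@@]23C)c(Br)c1C
A3 | alternative 2 | methyl 3-[(1R,6R)-1-methyl-2-oxo-6-(prop-1-en-2-yl)cyclohexyl]propanoate | O=C1CCC[C@H](C(C)=C)[C@@]1(C)CCC(=O)OC
A4 | alternative 2 | methyl 3-[(1R,6R)-3-ethynyl-1-methyl-2-(3-methyl-2-oxobut-3-en-1-yl)-6-(prop-1-en-2-yl)cyclohex-2-en-1-yl]propanoate | C#CC1=C(CC(=O)C(C)=C)[C@](C)(CCC(=O)OC)[C@@H](C(C)=C)CC1
A5 | alternative 3 | methyl 3-[(1S)-5-bromo-7-methoxy-1,6-dimethyl-2-oxo-1,2,3,4-tetrahydronaphthalen-1-yl]propanoate | COc1cc2c(CCC(=O)[C@@]2(C)CCC(=O)OC)c(Br)c1C
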